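**Retrosynthesis**
1. Ring 2 (the pyran, with the C1 acylal and the C3=C4 enol ether) is closed last. A C1 aldehyde, a C3 dioxolane and an isovalerate donor undergo one acylative cyclodehydration.
2. C7-OAc and the C8(OH)–C10H2OH unit come from CBS reduction of an α-methylene cyclopentanone, acetylation, and OsO4 dihydroxylation of the exocyclic alkene. Attack is from the face anti to C7-OAc and the trans C9 acetal.
3. The exocyclic enone comes from C8 aminomethylation of an α-nitroketone (the nitro group blocks C6), then denitration and Hofmann-type elimination. The α-nitroketone is the oxidised Henry alcohol.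
4. The cyclopentane and the C5 stereocentre come from an organocatalytic enamine Michael / intramolecular Henry cascade of succinaldehyde with a nitroalkene carrying the C3–C4–C11 unit, which is built from ethyl dioxolanylacetate.

**Assumptions:**
- C4 in 2–6 is a labile stereocentre formed as a racemate; it becomes sp² in step 16, so both epimers converge.
- C6 and C7 in 8–10 are undefined and are erased later.
- Succinaldehyde is generated in situ from commercial 2,5-dimethoxytetrahydrofuran.
- The catalyst and CBS handedness named are assumed to give the drawn configuration.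
- Faces are defined with the ring drawn C5→C6→C7→C8→C9 counter-clockwise seen from above. The target then has the C5 side chain (C4) down, C7-OAc up, C8-OH down, C10 up and C1 down (cis ring fusion). Intermediates 8–17 carry C1 up (trans to C4).

**Step 1**
Reactants: 1 ethyl 2-(1,3-dioxolan-2-yl)acetate
Product: 2 ethyl 2-(1,3-dioxolan-2-yl)-3-hydroxypropanoate (racemic)
Conditions: LDA, THF, –78 °C; then monomeric HCHO, –78 → 0 °C
Reagents that add atoms: formaldehyde, C=O
Why: Ester-enolate aldol (hydroxymethylation) places the future C11 carbon; the low temperature avoids β-elimination of the dioxolane oxygen.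

**Step 2**
Reactants: 2
Product: 3 2-(1,3-dioxolan-2-yl)propane-1,3-diol
Conditions: LiAlH4, THF, 0 °C
Reagents that add atoms: none
Why: Ester reduction; the dioxolane is stable to hydride.

**Step 3**
Reactants: 3
Product: 4 2-(1,3-dioxolan-2-yl)-3-hydroxypropyl 3-methylbutanoate (racemic)
Conditions: isovaleryl chloride (0.95 equiv), Et3N, DMAP (cat.), CH2Cl2, –20 °C
Reagents that add atoms: isovaleryl chloride, CC(C)CC(=O)Cl
Why: Statistical mono-acylation of the symmetric diol installs the C11 isovalerate.

**Step 4**
Reactants: 4
Product: 5 2-(1,3-dioxolan-2-yl)-3-oxopropyl 3-methylbutanoate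
Conditions: Dess–Martin periodinane, NaHCO3, CH2Cl2, 0 °C → rt
Reagents that add atoms: none
Why: Buffered oxidation of the primary alcohol to the aldehyde; the buffer limits β-elimination of the acyloxy group.

**Step 5**
Reactants: 5
Product: 6 (E)-2-(1,3-dioxolan-2-yl)-4-nitrobut-3-en-1-yl 3-methylbutanoate
Conditions: MeNO2, Et3N (cat.), 0 °C; then MsCl, Et3N, CH2Cl2, –20 → 0 °C
Reagents that add atoms: nitromethane, C[N+](=O)[O-]
Why: Henry addition followed by mesylation and E1cB elimination gives the E-nitroalkene carrying the C3–C4–C11 unit.

**Step 6**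
Reactants: 6 nitroalkene; 7 2,5-dimethoxytetrahydrofuran (precursor of succinaldehyde)
Product: 8 trans-4-hydroxy-3-nitro-2-[1-(1,3-dioxolan-2-yl)-2-(isovaleroyloxy)ethyl]cyclopentane-1-carbaldehyde (C5 side chain and C9 CHO trans; C6 and C7 undefined)
Conditions: 7 hydrolysed first (H2O, 0.1 M HCl, 50 °C; then NaHCO3 to pH 7) and used directly; then 6, (S)-diphenylprolinol TMS ether (20 mol %), PhCO2H (20 mol %), CHCl3, 4 °C; then Et3N (20 mol %), rt
Reagents that add atoms: water, O (hydrolyses 7 to succinaldehyde, losing 2 MeOH)
Why: The catalyst-shielded enamine of succinaldehyde adds to the nitroalkene β-carbon and sets C5 (enamine Michael addition); the nitronate then closes onto the second aldehyde (intramolecular Henry), and C9 equilibrates through the enamine to the trans isomer.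

**Step 7**
Reactants: 8
Product: 9 C1 dimethyl acetal of 8
Conditions: CH(OMe)3, MeOH, PPTS (10 mol %), CH2Cl2, rt
Reagents that add atoms: trimethyl orthoformate, COC(OC)OC; methanol, CO
Why: Acetalisation of the more reactive aldehyde masks the epimerisable CHO and fixes C9 (trans) for the later facial selectivity; the dioxolane, deactivated by the β-acyloxy group, is untouched.

**Step 8**
Reactants: 9
Product: 10 α-nitroketone (C7=O)
Conditions: DMP, NaHCO3, CH2Cl2, rt
Reagents that add atoms: none
Why: Alcohol oxidation removes the C7 stereocentre and gives the nitro-activated ketone.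

**Step 9**
Reactants: 10
Product: 11 C8 Mannich base (C8–CH2NMe2) of the α-nitroketone
Conditions: LDA (2.05 equiv), THF, –78 °C; then CH2=NMe2+ I– (1.2 equiv), –78 → 0 °C
Reagents that add atoms: Eschenmoser's salt, C=[N+](C)C.[I-] (supplies the C10 CH2NMe2 unit)
Why: In the Weiler-type dianion, the first deprotonation forms the C6 nitronate and the second occurs only at the α′ carbon C8, so aminomethylation (Mannich) takes place regiospecifically at C8.

**Step 10**
Reactants: 11
Product: 12 C8 Mannich base ketone without the nitro group
Conditions: Bu3SnH, AIBN, PhH, 80 °C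
Reagents that add atoms: none
Why: Radical denitration of an α-nitroketone (Ono denitration) leaves C6 as CH2; it is done before the enone forms so that the tin hydride cannot reduce the exocyclic alkene.

**Step 11**
Reactants: 12
Product: 13 C8-methylene ketone (exocyclic enone)
Conditions: MeI (excess), CH2Cl2, rt; then aq. NaHCO3, THF, rt
Reagents that add atoms: none (MeI, CI, only quaternises the amine and leaves with it as Me3N)
Why: Quaternisation followed by E1cB/Hofmann-type elimination of NMe3 from the β-ammonium ketone places the exocyclic methylene (C10).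

**Step 12**
Reactants: 13
Product: 14 allylic alcohol with C7-OH up
Conditions: (R)-Me-CBS (20 mol %), BH3·SMe2, THF, –20 °C
Reagents that add atoms: none
Why: CBS 1,2-reduction of the enone is catalyst-controlled and delivers hydride to the down face, so C7-OH ends up. The substrate bias is weak because C5 (down) and C9 (up) are each 1,3 to the carbonyl.

**Step 13**
Reactants: 14
Product: 15 C7 acetate
Conditions: Ac2O, DMAP, Et3N, CH2Cl2, 0 °C
Reagents that add atoms: acetic anhydride, CC(=O)OC(C)=O
Why: Acetylation installs the final C7-OAc.

**Step 14**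
Reactants: 15
Product: 16 diol with C8-OH down and C10 (CH2OH) up
Conditions: OsO4 (5 mol %), NMO, acetone/H2O 9:1, 0 °C
Reagents that add atoms: NMO, C[N+]1([O-])CCOCC1
Why: Upjohn dihydroxylation of the exocyclic alkene occurs from the down face, anti to the C7-OAc and the trans-C9 acetal (both up), so C8-OH is down and the new CH2OH (C10) is up.

**Step 15**
Reactants: 16
Product: 17 C1 aldehyde (may rest as the C10–O–C1 lactol)
Conditions: PPTS (20 mol %), acetone/H2O 10:1, 50 °C
Reagents that add atoms: water, O
Why: The acyclic dimethyl acetal hydrolyses selectively over the deactivated dioxolane (acetal hydrolysis).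

**Step 16**
Reactants: 17
Product: 18 target
Conditions: TMS isovalerate (2.5 equiv), TMSOTf (3 equiv), i-Pr2NEt (4 equiv), CH2Cl2, –40 → 0 °C; then HF·pyridine, pyridine, THF, 0 °C
Reagents that add atoms: trimethylsilyl 3-methylbutanoate, CC(C)CC(=O)O[Si](C)(C)C
Why: Proposed new method: TMSOTf opens the dioxolane to a C3 oxocarbenium; the C1 carbonyl oxygen closes the six-membered ring; TMS isovalerate captures the C1 oxocarbenium as the acylal; ionisation of the remaining C3–O bond with loss of C4–H gives the C3=C4 enol ether (net: aldehyde + dioxolane + RCO2H → 1-acyloxy enol ether + ethylene glycol). The closest known reactions are Gassman acetal-to-enol-ether conversion, Vorbrüggen-type acetal-to-acylal exchange and Prins-type capture of oxocarbenium ions by a carbonyl oxygen. The C8/C10 diol is silylated in situ, which stops lactol formation and lets C9 epimerise through the silyl enol ether or enamine-type equilibrium. Only the cis-fused ring can close, so C9 is funnelled to the cis ring fusion, and axial anomeric capture sets C1.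

**Compound list**
1 | ethyl 2-(1,3-dioxolan-2-yl)acetate | CCOC(=O)CC1OCCO1 | starting material
2 | ethyl 2-(1,3-dioxolan-2-yl)-3-hydroxypropanoate (racemic) | CCOC(=O)C(CO)C1OCCO1 | intermediate
3 | 2-(1,3-dioxolan-2-yl)propane-1,3-diol | OCC(CO)C1OCCO1 | intermediate
4 | 2-(1,3-dioxolan-2-yl)-3-hydroxypropyl 3-methylbutanoate | CC(C)CC(=O)OCC(CO)C1OCCO1 | intermediate
5 | 2-(1,3-dioxolan-2-yl)-3-oxopropyl 3-methylbutanoate | CC(C)CC(=O)OCC(C=O)C1OCCO1 | intermediate
6 | (E)-2-(1,3-dioxolan-2-yl)-4-nitrobut-3-en-1-yl 3-methylbutanoate | CC(C)CC(=O)OCC(/C=C/[N+](=O)[O-])C1OCCO1 | intermediate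
7 | 2,5-dimethoxytetrahydrofuran (succinaldehyde precursor) | COC1CCC(OC)O1 | starting material
8 | Michael/Henry cyclopentane (C6-NO2, C7-OH, C9-CHO, C9 trans to C5 side chain) | OC1C([N+](=O)[O-])[C@H](C(COC(=O)CC(C)C)C2OCCO2)[C@@H](C=O)C1 | intermediate
9 | C1 dimethyl acetal of 8 | OC1C([N+](=O)[O-])[C@H](C(COC(=O)CC(C)C)C2OCCO2)[C@@H](C(OC)OC)C1 | intermediate
10 | α-nitroketone (C7=O) | O=C1C([N+](=O)[O-])[C@H](C(COC(=O)CC(C)C)C2OCCO2)[C@@H](C(OC)OC)C1 | intermediate
11 | C8 Mannich base of the nitroketone | O=C1C([N+](=O)[O-])[C@H](C(COC(=O)CC(C)C)C2OCCO2)[C@@H](C(OC)OC)C1CN(C)C | intermediate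
12 | C8 Mannich base ketone (denitrated) | O=C1C[C@H](C(COC(=O)CC(C)C)C2OCCO2)[C@@H](C(OC)OC)C1CN(C)C | intermediate
13 | C8-methylene ketone | O=C1C[C@H](C(COC(=O)CC(C)C)C2OCCO2)[C@@H](C(OC)OC)C1=C | intermediate
14 | allylic alcohol (C7-OH up) | O[C@H]1C[C@H](C(COC(=O)CC(C)C)C2OCCO2)[C@@H](C(OC)OC)C1=C | intermediate
15 | C7 acetate | CC(=O)O[C@H]1C[C@H](C(COC(=O)CC(C)C)C2OCCO2)[C@@H](C(OC)OC)C1=C | intermediate
16 | diol (C8-OH down, C10-OH up) | CC(=O)O[C@H]1C[C@H](C(COC(=O)CC(C)C)C2OCCO2)[C@@H](C(OC)OC)[C@@]1(O)CO | intermediate
17 | C1 aldehyde | CC(=O)O[C@H]1C[C@H](C(COC(=O)CC(C)C)C2OCCO2)[C@@H](C=O)[C@@]1(O)CO | intermediate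
18 | target | CC(=O)O[C@H]1C[C@@H]2C(COC(=O)CC(C)C)=CO[C@@H](OC(=O)CC(C)C)[C@@H]2[C@@]1(O)CO | target

**Total step count:** 16. **Longest linear sequence:** 16 (steps 1–5 build nitroalkene 6, which enters the cascade at step 6; 7 is commercial).

**Three steps most likely to fail**
1. **Step 16 (proposed new acylative cyclisation).** The closure may stall at the C10–O–C1 lactol, C9 may not funnel to the cis ring fusion, or C1 may form with poor anomeric selectivity. Fallback: hydrolyse both acetals of 17 (aq. HCl, THF) to the 1,5-dialdehyde, which cyclises to the cis-fused 1-hydroxy enol-ether lactol as in iridoid aglycone chemistry; then acylate the lactol with isovaleric anhydride/DMAP after transient TMS protection of the diol.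
2. **Step 14 (OsO4 facial selectivity).** The C8 configuration depends on attack anti to C7-OAc and the trans-C9 acetal. Fallback: reduce 13 with (S)-Me-CBS to the C7-OH-down epimer and do a Donohoe OsO4·TMEDA hydroxyl-directed dihydroxylation (syn to OH, down face). Then protect the primary OH as its TBS ether, invert C7 by Mitsunobu with AcOH to give the C7-OAc up, and remove the TBS group.
3. **Step 9 (regiospecific α′-aminomethylation of the nitroketone dianion).** The dianion may mis-metalate at the isovalerate α-CH2 or aminomethylate at C6. Fallback: use 2-(acetoxymethyl)succinaldehyde as the donor in step 6, so C10 is present from the start. After oxidation and denitration of the cascade product, the exocyclic enone forms by DBU-induced E1cB loss of AcOH from the β-acetoxy ketone.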